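Everything rests on disconnecting ring C of the flavone half at C8a–O1, C4a–C4 and O1–C2, which leads back to a 3,5-dialkoxybenzyne and an arylpropiolic acid that already carries the diaryl ether. The feature exploited is that O1 (on C8a) and the C4 carbonyl (on C4a) are neighbours on ring A, with the C5 oxygen next to C4a: a 3-alkoxyaryne takes up the carboxylate oxygen and the acyl group at exactly these carbons, and the liberated phenoxide closes the pyranone in the same flask. The precursors are a 3,5-dimethoxy-2-silylphenyl triflate and an ether-only propiolic acid; the (2S)-flavanone ring is annulated afterwards.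

Key step: step 8

Remarks on the design
- Ring A of the flavone is carried as its 5,7-dimethyl ether. A 3-benzyloxy-5-methoxyphenyl carbamate has two different ortho positions, each flanked by an ether oxygen, so its silylation would give two aryne precursors and a partly reversed 5/7 ether pattern. In 3,5-dimethoxyphenol the two ortho positions are equivalent; the C5 methyl ether is removed later by chelation-controlled cleavage.
- The pyranone ring of the second half is closed while the acetyl group has only one free ortho hydroxyl. Freeing the second ortho oxygen first would let the ring close in either direction and give the 6-aryloxy and the 8-aryloxy isomers.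
- Both peri methyl ethers are cleaved before the stereocentre exists, so no Lewis acid meets the flavanone; the stereocentre is set by catalysis on a chromone.

Assumption: the sense of induction in step 13 is taken to follow the quadrant model for rhodium/atropisomeric bisphosphine additions to cyclic enones ((S)-ligand giving 2S). It is to be confirmed on a simple chromone, and the ligand antipode is used if the sense is reversed.

Step 1
Reactants: 1 3,5-dimethoxyphenol
Product: 2 3,5-dimethoxyphenyl N-isopropylcarbamate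
Conditions: i-PrNCO, Et3N (cat.), CH2Cl2, rt
Reagents that add atoms: isopropyl isocyanate, CC(C)N=C=O
Why: Amine-catalysed addition of the phenol to the isocyanate gives the carbamate needed as a cleavable directing group.

Step 2
Reactants: 2 3,5-dimethoxyphenyl N-isopropylcarbamate
Product: 5 3,5-dimethoxy-2-(trimethylsilyl)phenyl N-isopropylcarbamate, via N-silyl carbamate 3 (not isolated), via N-silyl C-silyl carbamate 4 (not isolated)
Conditions: TBSOTf, TMEDA, Et2O, 0 °C to rt; then TMEDA, n-BuLi (2.1 equiv), −78 °C; then TMSCl, −78 °C to rt; aq. NaHSO4 work-up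
Reagents that add atoms: chlorotrimethylsilane, C[Si](C)(C)Cl
Why: Directed ortho-metalation: transient N-silylation masks the N–H, the carbamate then directs lithiation to the position between itself and a methoxy group (both such positions are equivalent by symmetry), TMSCl traps the aryllithium, and the N–Si bond is hydrolysed in the work-up.

Step 3
Reactants: 5 3,5-dimethoxy-2-(trimethylsilyl)phenyl N-isopropylcarbamate
Product: 7 3,5-dimethoxy-2-(trimethylsilyl)phenyl trifluoromethanesulfonate, via silylphenol 6 (not isolated)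
Conditions: DBU, Et2NH, MeCN, 40 °C; then PhNTf2, rt
Reagents that add atoms: N-phenylbis(trifluoromethanesulfonimide), O=S(=O)(N(c1ccccc1)S(=O)(=O)C(F)(F)F)C(F)(F)F
Why: DBU deprotonates the N–H and the carbamate fragments by an E1cB path (the isocyanate is trapped by Et2NH as a urea); the phenoxide is triflated in the same pot under conditions mild enough to keep the C–Si bond.

Step 4
Reactants: 8 2,6-dimethoxyhydroquinone
Product: 9 4-(benzyloxy)-2,6-dimethoxyphenol
Conditions: BnBr (1.0 equiv), K2CO3 (1.1 equiv), degassed acetone, Ar, rt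
Reagents that add atoms: benzyl bromide, BrCc1ccccc1
Why: Williamson etherification with one equivalent of halide should take place at the C4 hydroxyl, which is both less hindered and more acidic than the C1 hydroxyl flanked by two methoxy groups; air is excluded to keep the hydroquinone from oxidising.

Step 5
Reactants: 9 4-(benzyloxy)-2,6-dimethoxyphenol; 10 4-fluorobenzaldehyde
Product: 11 4-[4-(benzyloxy)-2,6-dimethoxyphenoxy]benzaldehyde
Conditions: K2CO3, DMF, 120 °C, N2
Reagents that add atoms: none
Why: Nucleophilic aromatic substitution (addition–elimination) of fluoride activated by the para formyl group; the electron-rich phenoxide is a good nucleophile despite its two ortho substituents.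

Step 6
Reactants: 11 4-[4-(benzyloxy)-2,6-dimethoxyphenoxy]benzaldehyde
Product: 12 5-(benzyloxy)-2-[4-(2,2-dibromovinyl)phenoxy]-1,3-dimethoxybenzene
Conditions: CBr4, PPh3, CH2Cl2, 0 °C
Reagents that add atoms: carbon tetrabromide, BrC(Br)(Br)Br
Why: First stage of the Corey–Fuchs sequence, a Wittig-type olefination of the aldehyde by the dibromomethylene ylide formed from CBr4 and PPh3.

Step 7
Reactants: 12 5-(benzyloxy)-2-[4-(2,2-dibromovinyl)phenoxy]-1,3-dimethoxybenzene
Product: 14 3-{4-[4-(benzyloxy)-2,6-dimethoxyphenoxy]phenyl}propiolic acid, via lithium acetylide 13 (not isolated)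
Conditions: n-BuLi (2.2 equiv), THF, −78 °C; then CO2, −78 °C to rt; 1 M HCl work-up
Reagents that add atoms: carbon dioxide, O=C=O
Why: Second stage of the Corey–Fuchs sequence: bromine–lithium exchange and 1,2-shift give the alkyne, the second equivalent of base forms the acetylide, and carboxylation with CO2 gives the acid; the ethers are inert at −78 °C.

Step 8
Reactants: 7 3,5-dimethoxy-2-(trimethylsilyl)phenyl trifluoromethanesulfonate; 14 3-{4-[4-(benzyloxy)-2,6-dimethoxyphenoxy]phenyl}propiolic acid
Product: 17 2-{4-[4-(benzyloxy)-2,6-dimethoxyphenoxy]phenyl}-5,7-dimethoxy-4H-chromen-4-one, via 3,5-dimethoxybenzyne 15 (not isolated), via ortho-hydroxyaryl ynone 16 (not isolated)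
Conditions: 7 (1.5 equiv), CsF (4 equiv), THF, 125 °C, sealed tube
Reagents that add atoms: none
Why: Fluoride removes the silyl group of 7 with loss of triflate to give aryne 15; the caesium carboxylate of 14 adds through oxygen to the aryne carbon remote from the C3 methoxy group (future C8a, bond C8a–O1), and the aryl anion left on the carbon next to that methoxy group (future C4a) attacks the ester carbonyl through a four-membered transition state, so the acyl group moves from oxygen to carbon (bond C4–C4a) and the phenoxide of ynone 16 results. This phenoxide adds to the aryl-bearing alkyne carbon (bond O1–C2) and the vinyl anion is protonated at C3, which closes ring C in the 6-endo-dig mode. The closest known reaction type is the fluoride-induced insertion of arynes into the C–O bond of carboxylic acids to give ortho-hydroxyaryl ketones, which with arylpropiolic acids leads on to flavones. No stereocentre is formed. The step needs regioselective addition to the unsymmetrical aryne; this is secured by the inductive effect of the C3 methoxy group, which sends the nucleophile to the distal carbon and stabilises the anion on the proximal one, so the 5,7-dimethoxy ring A should form and not the 6,8-isomer. Closure to the flavone and not to the aurone (5-exo) is favoured by the polarisation of the ynone, and chemoselectivity is secured because 14 carries only ethers besides the acid.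

Step 9
Reactants: 17 2-{4-[4-(benzyloxy)-2,6-dimethoxyphenoxy]phenyl}-5,7-dimethoxy-4H-chromen-4-one
Product: 18 2-[4-(4-hydroxy-2,6-dimethoxyphenoxy)phenyl]-5,7-dimethoxy-4H-chromen-4-one
Conditions: H2 (1 atm), 10% Pd/C, EtOAc/THF, rt
Reagents that add atoms: none
Why: Catalytic hydrogenolysis of the aryl benzyl ether; the C2–C3 double bond of the pyranone is reduced far more slowly and the reaction is stopped when 17 is consumed.

Step 10
Reactants: 18 2-[4-(4-hydroxy-2,6-dimethoxyphenoxy)phenyl]-5,7-dimethoxy-4H-chromen-4-one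
Product: 19 2-[4-(3-acetyl-4-hydroxy-2,6-dimethoxyphenoxy)phenyl]-5,7-dimethoxy-4H-chromen-4-one
Conditions: AcOH, BF3·OEt2, 85 °C; then 10% aq. NaOAc
Reagents that add atoms: acetic acid, CC(=O)O
Why: BF3-promoted Friedel–Crafts (Fries-type) C-acetylation: the free phenol ring is by far the most electron-rich arene, its two open positions are equivalent and both lie ortho to the hydroxyl, the product is shielded from a second acylation as its boron chelate, and ring A of the flavone is deactivated by the complexed pyranone carbonyl.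

Step 11
Reactants: 19 2-[4-(3-acetyl-4-hydroxy-2,6-dimethoxyphenoxy)phenyl]-5,7-dimethoxy-4H-chromen-4-one
Product: 21 6-[4-(5,7-dimethoxy-4-oxo-4H-chromen-2-yl)phenoxy]-5,7-dimethoxy-4H-chromen-4-one, via enaminone 20 (not isolated)
Conditions: Me2NCH(OMe)2, toluene, 100 °C; evaporate; then conc. HCl, CH2Cl2, 40 °C
Reagents that add atoms: N,N-dimethylformamide dimethyl acetal, COC(OC)N(C)C
Why: Enaminone route to 2-unsubstituted chromones: condensation at the acetyl methyl group, then acid-promoted addition of the single free ortho phenol and loss of dimethylamine; since the other ortho oxygen is still a methyl ether, the ring can close in one direction only and the aryloxy group ends at C6.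

Step 12
Reactants: 21 6-[4-(5,7-dimethoxy-4-oxo-4H-chromen-2-yl)phenoxy]-5,7-dimethoxy-4H-chromen-4-one
Product: 22 5-hydroxy-6-[4-(5-hydroxy-7-methoxy-4-oxo-4H-chromen-2-yl)phenoxy]-7-methoxy-4H-chromen-4-one
Conditions: BCl3 (5 equiv), CH2Cl2, −20 to 0 °C; then MeOH, H2O
Reagents that add atoms: none
Why: Chelation-controlled ether cleavage: BCl3 binds between each pyranone carbonyl and its peri methoxy oxygen and chloride removes that methyl group, so only the two C5 ethers fall while the C7 methyl ethers and the diaryl ether, which cannot chelate, remain.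

Step 13
Reactants: 22 5-hydroxy-6-[4-(5-hydroxy-7-methoxy-4-oxo-4H-chromen-2-yl)phenoxy]-7-methoxy-4H-chromen-4-one; 23 4-(benzyloxy)phenylboronic acid
Product: 24 (2S)-2-[4-(benzyloxy)phenyl]-5-hydroxy-6-[4-(5-hydroxy-7-methoxy-4-oxo-4H-chromen-2-yl)phenoxy]-7-methoxychroman-4-one
Conditions: [Rh(OH)((S)-MeO-F12-BIPHEP)]2 (2.5 mol%; ligand = (S)-2,2'-bis[bis(3,4,5-trifluorophenyl)phosphino]-6,6'-dimethoxy-1,1'-biphenyl), 23 (2.5 equiv), 1,4-dioxane/H2O 10:1, 40 °C
Reagents that add atoms: none
Why: Hayashi–Miyaura asymmetric 1,4-addition: the aryl–rhodium species adds to C2 of the 2-unsubstituted chromone only (the flavone half is β,β-disubstituted and inert), the hydrogen-bonded phenols should be tolerated under base-free aqueous conditions, and the C2 stereocentre is set under catalyst control by the (S)-bisphosphine, which is expected to deliver the aryl group to the face giving 2S.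

Step 14
Reactants: 24 (2S)-2-[4-(benzyloxy)phenyl]-5-hydroxy-6-[4-(5-hydroxy-7-methoxy-4-oxo-4H-chromen-2-yl)phenoxy]-7-methoxychroman-4-one
Product: 25 (2S)-5-hydroxy-2-(4-hydroxyphenyl)-6-[4-(5-hydroxy-7-methoxy-4-oxo-4H-chromen-2-yl)phenoxy]-7-methoxychroman-4-one (CNP0202121.1)
Conditions: H2 (1 atm), 10% Pd/C, EtOAc/THF, rt
Reagents that add atoms: none
Why: Hydrogenolysis of the aryl benzyl ether under neutral conditions, which should leave the C2 stereocentre untouched because no acid or base that could open the flavanone ring is present.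

Compound list
1 | 3,5-dimethoxyphenol | COc1cc(O)cc(OC)c1 | starting material
2 | 3,5-dimethoxyphenyl N-isopropylcarbamate | CC(C)NC(=O)Oc1cc(OC)cc(OC)c1 | intermediate
3 | 3,5-dimethoxyphenyl N-(tert-butyldimethylsilyl)-N-isopropylcarbamate (formed in situ) | CC(C)N(C(=O)Oc1cc(OC)cc(OC)c1)[Si](C)(C)C(C)(C)C | intermediate
4 | 3,5-dimethoxy-2-(trimethylsilyl)phenyl N-(tert-butyldimethylsilyl)-N-isopropylcarbamate (formed in situ) | CC(C)N(C(=O)Oc1cc(OC)cc(OC)c1[Si](C)(C)C)[Si](C)(C)C(C)(C)C | intermediate
5 | 3,5-dimethoxy-2-(trimethylsilyl)phenyl N-isopropylcarbamate | CC(C)NC(=O)Oc1cc(OC)cc(OC)c1[Si](C)(C)C | intermediate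
6 | 3,5-dimethoxy-2-(trimethylsilyl)phenol (formed in situ) | COc1cc(O)c([Si](C)(C)C)c(OC)c1 | intermediate
7 | 3,5-dimethoxy-2-(trimethylsilyl)phenyl trifluoromethanesulfonate | COc1cc(OS(=O)(=O)C(F)(F)F)c([Si](C)(C)C)c(OC)c1 | intermediate
8 | 2,6-dimethoxyhydroquinone (2,6-dimethoxybenzene-1,4-diol) | COc1cc(O)cc(OC)c1O | starting material
9 | 4-(benzyloxy)-2,6-dimethoxyphenol | COc1cc(OCc2ccccc2)cc(OC)c1O | intermediate
10 | 4-fluorobenzaldehyde | O=Cc1ccc(F)cc1 | starting material
11 | 4-[4-(benzyloxy)-2,6-dimethoxyphenoxy]benzaldehyde | COc1cc(OCc2ccccc2)cc(OC)c1Oc1ccc(C=O)cc1 | intermediate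
12 | 5-(benzyloxy)-2-[4-(2,2-dibromovinyl)phenoxy]-1,3-dimethoxybenzene | COc1cc(OCc2ccccc2)cc(OC)c1Oc1ccc(C=C(Br)Br)cc1 | intermediate
13 | lithium {4-[4-(benzyloxy)-2,6-dimethoxyphenoxy]phenyl}acetylide (formed in situ) | COc1cc(OCc2ccccc2)cc(OC)c1Oc1ccc(C#C[Li])cc1 | intermediate
14 | 3-{4-[4-(benzyloxy)-2,6-dimethoxyphenoxy]phenyl}propiolic acid | COc1cc(OCc2ccccc2)cc(OC)c1Oc1ccc(C#CC(=O)O)cc1 | intermediate
15 | 3,5-dimethoxybenzyne (formed in situ) | COC1=CC(OC)=CC#C1 | intermediate
16 | 3-{4-[4-(benzyloxy)-2,6-dimethoxyphenoxy]phenyl}-1-(2-hydroxy-4,6-dimethoxyphenyl)prop-2-yn-1-one (formed in situ) | COc1cc(O)c(C(=O)C#Cc2ccc(Oc3c(OC)cc(OCc4ccccc4)cc3OC)cc2)c(OC)c1 | intermediate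
17 | 2-{4-[4-(benzyloxy)-2,6-dimethoxyphenoxy]phenyl}-5,7-dimethoxy-4H-chromen-4-one | COc1cc(OC)c2c(=O)cc(-c3ccc(Oc4c(OC)cc(OCc5ccccc5)cc4OC)cc3)oc2c1 | intermediate
18 | 2-[4-(4-hydroxy-2,6-dimethoxyphenoxy)phenyl]-5,7-dimethoxy-4H-chromen-4-one | COc1cc(OC)c2c(=O)cc(-c3ccc(Oc4c(OC)cc(O)cc4OC)cc3)oc2c1 | intermediate
19 | 2-[4-(3-acetyl-4-hydroxy-2,6-dimethoxyphenoxy)phenyl]-5,7-dimethoxy-4H-chromen-4-one | COc1cc(OC)c2c(=O)cc(-c3ccc(Oc4c(OC)cc(O)c(C(C)=O)c4OC)cc3)oc2c1 | intermediate
20 | 2-{4-[3-((E)-3-(dimethylamino)acryloyl)-4-hydroxy-2,6-dimethoxyphenoxy]phenyl}-5,7-dimethoxy-4H-chromen-4-one (formed in situ) | COc1cc(OC)c2c(=O)cc(-c3ccc(Oc4c(OC)cc(O)c(C(=O)/C=C/N(C)C)c4OC)cc3)oc2c1 | intermediate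
21 | 6-[4-(5,7-dimethoxy-4-oxo-4H-chromen-2-yl)phenoxy]-5,7-dimethoxy-4H-chromen-4-one | COc1cc(OC)c2c(=O)cc(-c3ccc(Oc4c(OC)cc5occc(=O)c5c4OC)cc3)oc2c1 | intermediate
22 | 5-hydroxy-6-[4-(5-hydroxy-7-methoxy-4-oxo-4H-chromen-2-yl)phenoxy]-7-methoxy-4H-chromen-4-one | COc1cc(O)c2c(=O)cc(-c3ccc(Oc4c(OC)cc5occc(=O)c5c4O)cc3)oc2c1 | intermediate
23 | 4-(benzyloxy)phenylboronic acid | OB(O)c1ccc(OCc2ccccc2)cc1 | starting material
24 | (2S)-2-[4-(benzyloxy)phenyl]-5-hydroxy-6-[4-(5-hydroxy-7-methoxy-4-oxo-4H-chromen-2-yl)phenoxy]-7-methoxychroman-4-one | COc1cc(O)c2c(=O)cc(-c3ccc(Oc4c(OC)cc5c(c4O)C(=O)C[C@@H](c4ccc(OCc6ccccc6)cc4)O5)cc3)oc2c1 | intermediate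
25 | (2S)-5-hydroxy-2-(4-hydroxyphenyl)-6-[4-(5-hydroxy-7-methoxy-4-oxo-4H-chromen-2-yl)phenoxy]-7-methoxychroman-4-one | COc1cc(O)c2c(=O)cc(-c3ccc(Oc4c(OC)cc5c(c4O)C(=O)C[C@@H](c4ccc(O)cc4)O5)cc3)oc2c1 | target

Total step count: 14 (steps 1–3 give the aryne precursor, steps 4–7 the acid, steps 8–14 the union and the endgame).
Longest linear sequence: 11 steps (steps 4–14, from 2,6-dimethoxyhydroquinone 8).

Steps most likely to fail

Step 8. The aryl anion may be protonated before the acyl group migrates, which leaves an aryl propiolate; the propiolate may also decarboxylate at the temperature needed, or the ynone may close 5-exo. The fallback builds the same flavone by chalcone chemistry and sets out from aldehyde 11. Claisen–Schmidt condensation of 11 with commercial 2'-hydroxy-4',6'-dimethoxyacetophenone (KOH, EtOH, rt) should give (E)-3-{4-[4-(benzyloxy)-2,6-dimethoxyphenoxy]phenyl}-1-(2-hydroxy-4,6-dimethoxyphenyl)prop-2-en-1-one F1. Oxidative cyclisation of this 2'-hydroxychalcone with catalytic I2 in DMSO at 130 °C returns to the route at flavone 17.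

Step 13. Carbometalation may be slow on the crowded, electron-rich trioxygenated chromone or in the presence of the chelated phenols, the two faces of C2 may be poorly distinguished, and the 5-hydroxyflavanone may lose optical purity by reversible ring opening in the warm aqueous medium. The fallback gives up asymmetric catalysis and sets out from acetophenone 19. Claisen–Schmidt condensation with 4-(benzyloxy)benzaldehyde (KOH, EtOH/THF, rt) should give the 2'-hydroxychalcone 2-[4-(3-{(E)-3-[4-(benzyloxy)phenyl]acryloyl}-4-hydroxy-2,6-dimethoxyphenoxy)phenyl]-5,7-dimethoxy-4H-chromen-4-one F2. Oxa-Michael closure (NaOAc, EtOH, reflux) gives racemic 2-[4-(benzyloxy)phenyl]-6-[4-(5,7-dimethoxy-4-oxo-4H-chromen-2-yl)phenoxy]-5,7-dimethoxychroman-4-one F3. BCl3 with pentamethylbenzene (CH2Cl2, −78 to 0 °C) cleaves the benzyl ether and both peri methyl ethers to give the racemic target, rac-5-hydroxy-2-(4-hydroxyphenyl)-6-[4-(5-hydroxy-7-methoxy-4-oxo-4H-chromen-2-yl)phenoxy]-7-methoxychroman-4-one F4. Preparative HPLC on an amylose tris(3,5-dimethylphenylcarbamate) phase separates the unwanted (2R)-5-hydroxy-2-(4-hydroxyphenyl)-6-[4-(5-hydroxy-7-methoxy-4-oxo-4H-chromen-2-yl)phenoxy]-7-methoxychroman-4-one F5 and returns to the route at target 25.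

Step 4. Alkylation may occur at the wrong hydroxyl or at both, and the hydroquinone may be oxidised to the quinone under base. The fallback fixes the position of the benzyl group by construction and sets out from 3,5-dimethoxyphenol 1. Vilsmeier–Haack formylation (POCl3, DMF) para to the hydroxyl gives 4-hydroxy-2,6-dimethoxybenzaldehyde F6, which is separated from the minor ortho isomer. Benzylation (BnBr, K2CO3, DMF) gives 4-(benzyloxy)-2,6-dimethoxybenzaldehyde F7. Baeyer–Villiger oxidation of this electron-rich aldehyde (mCPBA, CH2Cl2) gives 4-(benzyloxy)-2,6-dimethoxyphenyl formate F8, and methanolysis (K2CO3, MeOH) returns to the route at phenol 9.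

Further compounds
F1 | step 8 | (E)-3-{4-[4-(benzyloxy)-2,6-dimethoxyphenoxy]phenyl}-1-(2-hydroxy-4,6-dimethoxyphenyl)prop-2-en-1-one | COc1cc(O)c(C(=O)/C=C/c2ccc(Oc3c(OC)cc(OCc4ccccc4)cc3OC)cc2)c(OC)c1
F2 | step 13 | 2-[4-(3-{(E)-3-[4-(benzyloxy)phenyl]acryloyl}-4-hydroxy-2,6-dimethoxyphenoxy)phenyl]-5,7-dimethoxy-4H-chromen-4-one | COc1cc(OC)c2c(=O)cc(-c3ccc(Oc4c(OC)cc(O)c(C(=O)/C=C/c5ccc(OCc6ccccc6)cc5)c4OC)cc3)oc2c1
F3 | step 13 | racemic 2-[4-(benzyloxy)phenyl]-6-[4-(5,7-dimethoxy-4-oxo-4H-chromen-2-yl)phenoxy]-5,7-dimethoxychroman-4-one | COc1cc(OC)c2c(=O)cc(-c3ccc(Oc4c(OC)cc5c(c4OC)C(=O)CC(c4ccc(OCc6ccccc6)cc4)O5)cc3)oc2c1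
F4 | step 13 | racemic 5-hydroxy-2-(4-hydroxyphenyl)-6-[4-(5-hydroxy-7-methoxy-4-oxo-4H-chromen-2-yl)phenoxy]-7-methoxychroman-4-one | COc1cc(O)c2c(=O)cc(-c3ccc(Oc4c(OC)cc5c(c4O)C(=O)CC(c4ccc(O)cc4)O5)cc3)oc2c1
F5 | step 13 | (2R)-5-hydroxy-2-(4-hydroxyphenyl)-6-[4-(5-hydroxy-7-methoxy-4-oxo-4H-chromen-2-yl)phenoxy]-7-methoxychroman-4-one | COc1cc(O)c2c(=O)cc(-c3ccc(Oc4c(OC)cc5c(c4O)C(=O)C[C@H](c4ccc(O)cc4)O5)cc3)oc2c1
F6 | step 4 | 4-hydroxy-2,6-dimethoxybenzaldehyde | COc1cc(O)cc(OC)c1C=O
F7 | step 4 | 4-(benzyloxy)-2,6-dimethoxybenzaldehyde | COc1cc(OCc2ccccc2)cc(OC)c1C=O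
F8 | step 4 | 4-(benzyloxy)-2,6-dimethoxyphenyl formate | COc1cc(OCc2ccccc2)cc(OC)c1OC=O
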